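Numbering (daucane): ring A = cyclopentane C1–C5 [C1 C(CH3), C2 CH(OAc), C3 CH2, C4 C(OH)(iPr), C5 CH]. Ring B = cycloheptene C1, C5–C10 [C6 CH(O-anisoyl), C7 CH2, C8 C(CH3)=, C9 =CH, C10 CH2]. β = face of the C1 methyl group.
Enabling feature: in ring B the lone methylene C7 separates C6 from C8=C9, and C5–H/C6–O is a masked C5=C6 bond. This skipped diene C5=C6–C7–C8=C9, lying opposite the C1–C10 bond, is the retron of a divinylcyclopropane Cope rearrangement, and the C4 hydroxyl of ring A sits homoallylic to the C6–C8 axis.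
Key disconnection: break C1–C10, re-make a temporary C6–C8 bond (cyclopropane C6–C7–C8), then excise C7 as a zinc carbenoid. The bicyclic hydroxy-dienone goes back to a flat monocyclic (Z)-trienone with C4 as its only stereocentre.
Before the key step, the trienone comes from a ring-A vinylogous ester and a (Z)-dienyllithium (Stork–Danheiser union). After it, the C4 hydroxyl directs reduction at C2, epoxidation of C5=C6 and reduction at C6, and two acylations finish.
Ring order: ring A is bought. The temporary three-membered ring is closed and opened again within the key step, and ring B is closed last, in that same step.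

Key step: step 7

Assumption: the facial sense of the oxaziridine in step 2 is inferred from related cyclic tetrasubstituted enolates. Both antipodes of the reagent are commercial, so the other one is used if a pilot run shows the opposite sense.

Step 1
Reactants: 1 3-ethoxy-2-methylcyclopent-2-en-1-one
Product: 3 (±)-3-ethoxy-2-methyl-5-(propan-2-yl)cyclopent-2-en-1-one, via lithium enolate 2 (not isolated)
Conditions: LiN(iPr)2, THF, −78 °C; 2-iodopropane, DMPU, −78 → 0 °C
Reagents that add atoms: 2-iodopropane, CC(C)I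
Why: Kinetic α′-deprotonation of the vinylogous ester gives cross-conjugated enolate 2, which is alkylated at C4 by the secondary iodide in the dipolar medium (enolate SN2 alkylation as used ahead of Stork–Danheiser transpositions); the new centre is racemic and is planarised again in step 2.

Step 2
Reactants: 3 (±)-3-ethoxy-2-methyl-5-(propan-2-yl)cyclopent-2-en-1-one
Product: 5 (5R)-3-ethoxy-5-hydroxy-2-methyl-5-(propan-2-yl)cyclopent-2-en-1-one, via sodium enolate 4 (not isolated)
Conditions: NaN(SiMe3)2, THF, −78 °C; (−)-(8,8-dichlorocamphorylsulfonyl)oxaziridine, −78 °C; AcOH; recrystallisation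
Reagents that add atoms: (−)-(8,8-dichlorocamphorylsulfonyl)oxaziridine, CC1(C)[C@H]2CC[C@@]13CS(=O)(=O)N4O[C@]34C2(Cl)Cl
Why: Davis asymmetric enolate hydroxylation: tetrasubstituted enolate 4 attacks the oxaziridine oxygen in an SN2-type open transition state in which the dichlorocamphor skeleton shields one enolate face, which should set C4 as R, and recrystallisation is planned to bring 5 to enantiopurity.

Step 3
Reactants: 6 prop-2-yn-1-ol
Product: 8 (2Z)-3-iodo-2-methylprop-2-en-1-ol, via vinylmagnesium alkoxide 7 (not isolated)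
Conditions: MeMgBr, CuI (10 mol %), THF, −10 → 23 °C; I2, −10 °C; 1 M HCl
Reagents that add atoms: methylmagnesium bromide, C[Mg]Br; iodine, II
Why: Copper-catalysed anti-carbomagnesiation of the propargylic alkoxide places CH3 on the internal carbon and magnesium cis to CH2O in a five-membered chelate (7), and iodinolysis with retention fixes the Z geometry.

Step 4
Reactants: 8 (2Z)-3-iodo-2-methylprop-2-en-1-ol
Product: 9 (2Z)-3-iodo-2-methylprop-2-enal
Conditions: MnO2, CH2Cl2, 23 °C, dark
Reagents that add atoms: none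
Why: Heterogeneous MnO2 oxidation of the allylic alcohol is neutral and fast, so the isomerisation-prone Z-β-iodoenal should keep its geometry when it is used at once.

Step 5
Reactants: 9 (2Z)-3-iodo-2-methylprop-2-enal
Product: 10 (1Z)-1-iodo-2-methylbuta-1,3-diene
Conditions: MePPh3Br, n-BuLi, THF, 0 °C; 9, −78 → 0 °C
Reagents that add atoms: methyltriphenylphosphonium bromide, C[P+](c1ccccc1)(c1ccccc1)c1ccccc1.[Br-]
Why: Wittig methylenation with the non-stabilised ylide touches only the aldehyde, leaves the C–I bond and the Z double bond intact, and gives a volatile diene that is carried on as a solution.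

Step 6
Reactants: 10 (1Z)-1-iodo-2-methylbuta-1,3-diene; 5 (5R)-3-ethoxy-5-hydroxy-2-methyl-5-(propan-2-yl)cyclopent-2-en-1-one
Product: 14 (4R)-4-hydroxy-2-methyl-3-[(1Z)-2-methylbuta-1,3-dien-1-yl]-4-(propan-2-yl)cyclopent-2-en-1-one, via dienyllithium 11 (not isolated), via lithium alkoxide 12 (not isolated), via dilithium 1,2-adduct 13 (not isolated)
Conditions: 10, t-BuLi (2 equiv), Et2O, −78 °C; 5, MeLi (1 equiv), THF, −78 °C; combine, −78 → −30 °C; 1 M HCl, THF, 0 °C
Reagents that add atoms: water, O
Why: Stork–Danheiser transposition: iodine–lithium exchange with retention gives 11, which adds 1,2 to the ketone of pre-formed alkoxide 12, and cold dilute acid ionises the bis-allylic carbinol of 13 and hydrolyses the enol ether, so that the carbonyl moves to C2 and the dienyl chain ends on C5, while C4 is untouched and the short acid contact should preserve the Z geometry.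

Step 7
Reactants: 14 (4R)-4-hydroxy-2-methyl-3-[(1Z)-2-methylbuta-1,3-dien-1-yl]-4-(propan-2-yl)cyclopent-2-en-1-one
Product: 16 (3R,8aR)-3-hydroxy-6,8a-dimethyl-3-(propan-2-yl)-3,5,8,8a-tetrahydroazulen-1(2H)-one (4β-hydroxydauca-5,8-dien-2-one), via cis-divinylcyclopropane 15 (not isolated)
Conditions: Et2Zn, CH2I2, CH2Cl2, −15 → 0 °C; sat. aq NH4Cl; solvent switch without purification, PhMe, 95 °C
Reagents that add atoms: diiodomethane, ICI
Why: Et2Zn converts the C4 hydroxyl of 14 into a zinc alkoxide that carries the iodomethylzinc carbenoid and hands its CH2 (the future C7) in a concerted, stereospecific syn addition to the homoallylic C6=C8 bond, giving cis-divinylcyclopropane 15; after the carbenoid is quenched, heating drives a concerted [3,3] shift of 15 through the endo-boat transition state, which makes C1–C10 and breaks the temporary C6–C8 bond. The closest known reaction types are the hydroxyl-directed Simmons–Smith (Furukawa) cyclopropanation, methylene addition to the central bond of a cis-hexatriene, and the divinylcyclopropane–cycloheptadiene (Cope) rearrangement of 2-methyl-3-(2-vinylcyclopropyl)cyclopent-2-enones to angularly methylated hydroazulenones. The three-membered ring closes by a [2+1] cheletropic-type transfer, and ring B closes by the six-electron pericyclic C1–C10 bond formation (suprafacial on both allyl halves, driven by release of cyclopropane strain), so that the net event is a (6+1) annulation that can only deliver the cis,cis-diene C5=C6/C8=C9. C4 is the only control element: allylic strain twists the side chain out of the plane of ring A, the Z-placed vinyl group tucks over the face that bears OH and not the isopropyl group, and the alkoxide-bound carbenoid attacks the alkene face turned towards C4, which fixes 15 as 6R,8R; the boat geometry then relays this to C1, C10 bonding on the face opposite to the C4 hydroxyl, so that the quaternary centre is 1R with CH3 cis to OH. Chemoselectivity is needed among three C=C bonds and is secured by the C2 ketone, which deactivates the tetrasubstituted C1=C5 bond, and by distance, since the monosubstituted C9=C10 bond is the least nucleophilic and out of reach of the alkoxide. Over-cyclopropanation of the allylic-alcohol double bond C5=C6 of 16 is avoided because 15, slowed by the methyl group that points inward at the C1 terminus, should survive at 0 °C until the reagent has been destroyed.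

Step 8
Reactants: 16 4β-hydroxydauca-5,8-dien-2-one
Product: 17 (1S,3R,8aR)-6,8a-dimethyl-3-(propan-2-yl)-1,2,3,5,8,8a-hexahydroazulene-1,3-diol (dauca-5,8-diene-2α,4β-diol)
Conditions: Me4NBH(OAc)3, MeCN/AcOH, −25 °C
Reagents that add atoms: none
Why: Evans–Saksena reduction: the C4 hydroxyl exchanges onto boron and delivers hydride intramolecularly to the β face of the C2 ketone, which sets the 2α (2S) alcohol anti to the C4 hydroxyl.

Step 9
Reactants: 17 dauca-5,8-diene-2α,4β-diol
Product: 18 (1S,3R,8aR)-3-hydroxy-6,8a-dimethyl-3-(propan-2-yl)-1,2,3,5,8,8a-hexahydroazulen-1-yl acetate (2α-acetoxydauca-5,8-dien-4β-ol)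
Conditions: Ac2O, pyridine, DMAP (cat.), CH2Cl2, 0 → 23 °C
Reagents that add atoms: acetic anhydride, CC(=O)OC(C)=O
Why: DMAP-catalysed acetylation is selective for the secondary C2 alcohol because the C4 alcohol is tertiary and flanked by the isopropyl group.

Step 10
Reactants: 18 2α-acetoxydauca-5,8-dien-4β-ol
Product: 19 2α-acetoxy-5β,6β-epoxydauc-8-en-4β-ol
Conditions: VO(acac)2 (5 mol %), t-BuOOH, CH2Cl2, 0 °C
Reagents that add atoms: tert-butyl hydroperoxide, CC(C)(C)OO
Why: Hydroxyl-directed VO(acac)2/t-BuOOH epoxidation: the tertiary allylic C4 alkoxide binds vanadium and the peroxide, so oxygen goes only to C5=C6 and to its β face (syn to OH), and the isolated C8=C9 bond is not touched.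

Step 11
Reactants: 19 2α-acetoxy-5β,6β-epoxydauc-8-en-4β-ol
Product: 20 2α-acetoxy-5αH-dauc-8-ene-4β,6β-diol
Conditions: Cp2TiCl2, Mn, H2O, THF, 23 °C
Reagents that add atoms: none
Why: Nugent–RajanBabu reductive epoxide opening: Cp2TiCl (trivalent titanium, made from Cp2TiCl2 and Mn) cleaves the C5–O bond by single-electron transfer to give the tertiary C5 radical, which takes a hydrogen atom from the aqua complex of Cp2TiCl on the α face because the β face carries the bulky C6 titanoxy group, the C1 methyl and the C4 oxygen, so that the trans ring fusion (5α-H) should result.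

Step 12
Reactants: 20 2α-acetoxy-5αH-dauc-8-ene-4β,6β-diol
Product: 21 2α-acetoxy-4β-hydroxy-5αH-dauc-8-en-6-one
Conditions: Dess–Martin periodinane, pyridine, CH2Cl2, 0 °C
Reagents that add atoms: none
Why: Dess–Martin oxidation under pyridine buffering converts the only secondary alcohol to the ketone without acid or base strong enough to move C8=C9 into conjugation, to epimerise C5 or to trigger retro-aldol cleavage.

Step 13
Reactants: 21 2α-acetoxy-4β-hydroxy-5αH-dauc-8-en-6-one
Product: 22 2α-acetoxy-5αH-dauc-8-ene-4β,6α-diol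
Conditions: Me4NBH(OAc)3, MeCN/AcOH, −30 °C
Reagents that add atoms: none
Why: Second Evans–Saksena reduction: boron bound to the β C4 hydroxyl delivers hydride to the β face of the C6 ketone through a six-membered chair-like transition state, which gives the 1,3-anti diol with the 6α (6S) alcohol.

Step 14
Reactants: 22 2α-acetoxy-5αH-dauc-8-ene-4β,6α-diol
Product: 23 2α-acetoxy-6α-(4-methoxybenzoyloxy)-5αH-dauc-8-en-4β-ol (target, 1R,2S,4R,5S,6S)
Conditions: 4-MeOC6H4COCl, Et3N, DMAP, CH2Cl2, 23 → 40 °C
Reagents that add atoms: 4-methoxybenzoyl chloride, COc1ccc(cc1)C(Cl)=O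
Why: DMAP-catalysed acyl transfer (Steglich-type catalysis) esterifies the only secondary alcohol, the tertiary C4 hydroxyl being inert, and gives the target.

Compound list
1 | 3-ethoxy-2-methylcyclopent-2-en-1-one | CCOC1=C(C)C(=O)CC1 | starting material
2 | lithium enolate of 1 | [Li+].CCOC1=C(C)C([O-])=CC1 | intermediate
3 | (±)-3-ethoxy-2-methyl-5-(propan-2-yl)cyclopent-2-en-1-one | CCOC1=C(C)C(=O)C(C(C)C)C1 | intermediate
4 | sodium enolate of 3 | [Na+].CCOC1=C(C)C([O-])=C(C(C)C)C1 | intermediate
5 | (5R)-3-ethoxy-5-hydroxy-2-methyl-5-(propan-2-yl)cyclopent-2-en-1-one | CCOC1=C(C)C(=O)[C@](O)(C(C)C)C1 | intermediate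
6 | prop-2-yn-1-ol | C#CCO | starting material
7 | (Z)-[3-(bromomagnesiooxy)-2-methylprop-1-en-1-yl]magnesium bromide | Br[Mg]/C=C(/C)CO[Mg]Br | intermediate
8 | (2Z)-3-iodo-2-methylprop-2-en-1-ol | I/C=C(/C)CO | intermediate
9 | (2Z)-3-iodo-2-methylprop-2-enal | I/C=C(/C)C=O | intermediate
10 | (1Z)-1-iodo-2-methylbuta-1,3-diene | I/C=C(/C)C=C | intermediate
11 | [(1Z)-2-methylbuta-1,3-dien-1-yl]lithium | [Li]/C=C(/C)C=C | intermediate
12 | lithium alkoxide of 5 | [Li+].CCOC1=C(C)C(=O)[C@]([O-])(C(C)C)C1 | intermediate
13 | dilithium salt of the 1,2-adduct of 11 to 12 (new carbinol centre inconsequential) | [Li+].[Li+].CCOC1=C(C)C([O-])(/C=C(/C)C=C)[C@]([O-])(C(C)C)C1 | intermediate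
14 | (4R)-4-hydroxy-2-methyl-3-[(1Z)-2-methylbuta-1,3-dien-1-yl]-4-(propan-2-yl)cyclopent-2-en-1-one | CC1=C(/C=C(/C)C=C)[C@](O)(C(C)C)CC1=O | intermediate
15 | (4R)-3-[(1R,2R)-2-ethenyl-2-methylcyclopropyl]-4-hydroxy-2-methyl-4-(propan-2-yl)cyclopent-2-en-1-one | CC1=C([C@@H]2C[C@]2(C)C=C)[C@](O)(C(C)C)CC1=O | intermediate
16 | (3R,8aR)-3-hydroxy-6,8a-dimethyl-3-(propan-2-yl)-3,5,8,8a-tetrahydroazulen-1(2H)-one | O=C1C[C@@](O)(C(C)C)C2=CCC(C)=CC[C@@]12C | intermediate
17 | (1S,3R,8aR)-6,8a-dimethyl-3-(propan-2-yl)-1,2,3,5,8,8a-hexahydroazulene-1,3-diol | O[C@H]1C[C@@](O)(C(C)C)C2=CCC(C)=CC[C@@]12C | intermediate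
18 | (1S,3R,8aR)-3-hydroxy-6,8a-dimethyl-3-(propan-2-yl)-1,2,3,5,8,8a-hexahydroazulen-1-yl acetate | CC(=O)O[C@H]1C[C@@](O)(C(C)C)C2=CCC(C)=CC[C@@]12C | intermediate
19 | 2α-acetoxy-5β,6β-epoxydauc-8-en-4β-ol | CC(=O)O[C@H]1C[C@@](O)(C(C)C)[C@@]2(O3)[C@H]3CC(C)=CC[C@@]12C | intermediate
20 | 2α-acetoxy-5αH-dauc-8-ene-4β,6β-diol | O[C@@H]1CC(C)=CC[C@@]2(C)[C@@H](OC(C)=O)C[C@@](O)(C(C)C)[C@H]12 | intermediate
21 | 2α-acetoxy-4β-hydroxy-5αH-dauc-8-en-6-one | O=C1CC(C)=CC[C@@]2(C)[C@@H](OC(C)=O)C[C@@](O)(C(C)C)[C@H]12 | intermediate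
22 | 2α-acetoxy-5αH-dauc-8-ene-4β,6α-diol | O[C@H]1CC(C)=CC[C@@]2(C)[C@@H](OC(C)=O)C[C@@](O)(C(C)C)[C@H]12 | intermediate
23 | 2α-acetoxy-6α-(4-methoxybenzoyloxy)-5αH-dauc-8-en-4β-ol | COc1ccc(C(=O)O[C@H]2CC(C)=CC[C@@]3(C)[C@@H](OC(C)=O)C[C@@](O)(C(C)C)[C@H]23)cc1 | target

Total step count: 14. Longest linear sequence: 12 steps (6 → 23, steps 3–14).

Steps most likely to fail

1. Step 7. Methylene transfer may go to the terminal vinyl group or to the wrong face of C6=C8 (poor chemo- or facial selectivity). The rearrangement may also start early and be followed by over-cyclopropanation.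
Fallback: the cyclopropane is made before the union and under reagent control.
It sets out from 8. Charette asymmetric cyclopropanation [Zn(CH2I)2·DME, (4R,5R)-2-butyl-N,N,N′,N′-tetramethyl-1,3,2-dioxaborolane-4,5-dicarboxamide, CH2Cl2] gives [(1R,2R)-2-iodo-1-methylcyclopropyl]methanol F1. Dess–Martin oxidation gives (1R,2R)-2-iodo-1-methylcyclopropane-1-carbaldehyde F2, and Wittig methylenation gives (1R,2R)-1-ethenyl-2-iodo-1-methylcyclopropane F3.
t-BuLi converts F3 with retention into cis-(2-ethenyl-2-methylcyclopropyl)lithium F4, which adds to alkoxide 12 to give the dilithium cyclopropyl 1,2-adduct F5. Cold dilute HCl then leads to 15, where the route is rejoined for the thermal stage of step 7.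

2. Step 2. Facial discrimination by the oxaziridine may be insufficient, or γ-deprotonation may compete, leaving material of low enantiomeric purity.
Fallback: diastereomers are separated on a chiral enol ether instead of relying on reagent control.
It sets out from enolate 4, which is oxidised with achiral 2-(phenylsulfonyl)-3-phenyloxaziridine to racemic material, that is 5 together with (5S)-3-ethoxy-5-hydroxy-2-methyl-5-(propan-2-yl)cyclopent-2-en-1-one F6. Acid-catalysed exchange of ethoxy for (−)-menthyloxy (TsOH, PhMe, removal of EtOH) gives the (5R)-menthyl vinylogous ester F7 and the (5S)-menthyl vinylogous ester F8, which are separated by crystallisation or chromatography.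
F7 then takes the place of 5 in step 6. MeLi gives the lithium alkoxide of the menthyl ester F9, addition of 11 gives the dilithium menthyl 1,2-adduct F10, and cold dilute HCl releases menthol and comes back to the route at 14.

3. Step 11. The C5 radical may be reduced further and undergo β-elimination (deoxygenation, loss of the C4 or C6 oxygen), or hydrogen-atom transfer to C5 may show poor facial selectivity.
Fallback: the C6 carbonyl is reached by ionic transposition and the carbinol is rebuilt.
It sets out from 18. Babler–Dauben oxidative transposition with pyridinium chlorochromate, C5H5NH[CrO3Cl], in CH2Cl2 gives 2α-acetoxydauca-4,8-dien-6-one F11. Weitz–Scheffer epoxidation (t-BuOOH, DBU, CH2Cl2), expected on the β face away from the 2α-acetoxy group, gives 2α-acetoxy-4β,5β-epoxydauc-8-en-6-one F12. SmI2 in THF/MeOH at −78 °C then cleaves the C5–O bond next to the ketone, and protonation of the samarium enolate comes back to the route at 21.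

Further compounds
F1 | step 7 | [(1R,2R)-2-iodo-1-methylcyclopropyl]methanol | OC[C@@]1(C)C[C@H]1I
F2 | step 7 | (1R,2R)-2-iodo-1-methylcyclopropane-1-carbaldehyde | O=C[C@@]1(C)C[C@H]1I
F3 | step 7 | (1R,2R)-1-ethenyl-2-iodo-1-methylcyclopropane | C=C[C@@]1(C)C[C@H]1I
F4 | step 7 | cis-(2-ethenyl-2-methylcyclopropyl)lithium | [Li][C@@H]1C[C@]1(C)C=C
F5 | step 7 | dilithium cyclopropyl 1,2-adduct (F4 added to 12) | [Li+].[Li+].CCOC1=C(C)C([O-])([C@@H]2C[C@]2(C)C=C)[C@]([O-])(C(C)C)C1
F6 | step 2 | (5S)-3-ethoxy-5-hydroxy-2-methyl-5-(propan-2-yl)cyclopent-2-en-1-one | CCOC1=C(C)C(=O)[C@@](O)(C(C)C)C1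
F7 | step 2 | (5R)-5-hydroxy-2-methyl-3-{[(1R,2S,5R)-5-methyl-2-(propan-2-yl)cyclohexyl]oxy}-5-(propan-2-yl)cyclopent-2-en-1-one | CC(C)[C@@H]1CC[C@@H](C)C[C@H]1OC2=C(C)C(=O)[C@](O)(C(C)C)C2
F8 | step 2 | (5S)-5-hydroxy-2-methyl-3-{[(1R,2S,5R)-5-methyl-2-(propan-2-yl)cyclohexyl]oxy}-5-(propan-2-yl)cyclopent-2-en-1-one | CC(C)[C@@H]1CC[C@@H](C)C[C@H]1OC2=C(C)C(=O)[C@@](O)(C(C)C)C2
F9 | step 2 | lithium alkoxide of F7 | [Li+].CC(C)[C@@H]1CC[C@@H](C)C[C@H]1OC2=C(C)C(=O)[C@]([O-])(C(C)C)C2
F10 | step 2 | dilithium menthyl 1,2-adduct (11 added to F9) | [Li+].[Li+].CC(C)[C@@H]1CC[C@@H](C)C[C@H]1OC2=C(C)C([O-])(/C=C(/C)C=C)[C@]([O-])(C(C)C)C2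
F11 | step 11 | 2α-acetoxydauca-4,8-dien-6-one | CC(=O)O[C@H]1CC(C(C)C)=C2C(=O)CC(C)=CC[C@@]12C
F12 | step 11 | 2α-acetoxy-4β,5β-epoxydauc-8-en-6-one | CC(=O)O[C@H]1C[C@]2(C(C)C)O[C@@]23C(=O)CC(C)=CC[C@@]13C
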